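**Plan**

- Retrosynthesis: cut the quinone C–N bond, then both C11–aryl bonds back to one neopentyl iodide (20, used as its alkylzinc iodide 23) and two aryl bromides; in the decalin cut C9–C10 (retro-semipinacol, ring B shrinks to five), then C8–C9 (aldol) and C8–C10 (benzoin).
- Forward: ring A comes from 2-methylcyclohexane-1,3-dione; a five-membered ring B (C5–C6–C7–C8–C10) is closed on it by an intramolecular benzoin reaction and dehydrated to the C8 enone (C10=C1); a lactate unit (C9, its CH3, C11) is added to C8.
- Feature used: quaternary C9 lies between C8 (a future CH–CH3, so it can be a ketone) and ring-fusion C10. With C8 as a tertiary carbinol in the five-membered ring, bonded to sp2 C10 and to an exocyclic epoxide carbon C9, a 1,2-shift of C10 from C8 to C9 enlarges ring B to six and creates C9.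
- Stereochemistry: C5 from the chiral triazolium catalyst; C9 from (S)-lactic acid (self-regeneration of the stereocentre, then inversion in the shift); C8 and C10 together from one hydrogenation directed by the C9 hydroxymethyl group.
- Ends: 20 → alkylzinc iodide 23 → two Negishi couplings (with 22 and with 31); the quinone half is isomerised (exo → Δ3), oxidised and mono-hydrolysed; the aminoresorcinol half is unmasked; displacement of methoxide on the quinone joins the halves.

Key step: step 9

Remark on locants: C1–C11 are those of the sesquiterpene decalin of the target (C4 methylene carbon, C5 angular methyl carbon, C8 secondary methyl carbon, C9 quaternary carbon, C10 ring-fusion CH, C11 benzylic carbon); β is the face of the C5 methyl. The same locants are used for the bicyclic precursors.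

Assumption: the sense of induction in step 2 is taken to follow from the choice of precatalyst enantiomer; the enantiomer that gives (S)-C5 is used.

Remark: 11–14 are drawn as the 8β-hydroxy epimers expected from attack anti to the C5 methyl; the 8-epimers would be carried along, since C8 becomes a carbonyl in step 9.

**Route**

Step 1
Reactants: 1 2-methylcyclohexane-1,3-dione; 2 acrolein
Product: 3 3-(1-methyl-2,6-dioxocyclohexyl)propanal
Conditions: Et3N (cat.), EtOAc, 0 °C → rt
Reagents that add atoms: none
Why: Michael addition of the dione enolate to acrolein should C-alkylate the methyl-bearing carbon and build the (still prochiral) quaternary carbon C5.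

Step 2
Reactants: 3 3-(1-methyl-2,6-dioxocyclohexyl)propanal
Product: 4 (3aS,7aR)-7a-hydroxy-3a-methylhexahydro-1H-indene-1,4(2H)-dione
Conditions: cis-2-(pentafluorophenyl)-5a,10b-dihydro-4H,6H-indeno[2,1-b][1,2,4]triazolo[4,3-d][1,4]oxazin-2-ium tetrafluoroborate (10 mol %; enantiomer per the assumption), Et3N (10 mol %), toluene, rt
Reagents that add atoms: none
Why: N-heterocyclic carbene-catalysed intramolecular crossed benzoin reaction, in which the acyl anion equivalent adds 5-exo to one of the two enantiotopic ring carbonyls and the chiral triazolium selects between them, fixing C5 as S (ring B closed as a five-membered ring, C8–C10 bond).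

Step 3
Reactants: 4 cis-fused ketol
Product: 5 (3aS)-3a-methyl-3,3a,5,6-tetrahydro-1H-indene-1,4(2H)-dione
Conditions: SOCl2, pyridine, CH2Cl2, −20 → 0 °C
Reagents that add atoms: none
Why: dehydration of the tertiary α-ketol through its chlorosulfite; C1 is the only neighbour of C10 that carries hydrogen, so the conjugated C8(=O)–C10=C1 enone should form as one regioisomer and C10 becomes the sp2 carbon needed in step 9.

Step 4
Reactants: 5 enedione
Product: 6 (3a'S)-3a'-methyl-2',3',5',6'-tetrahydrospiro[[1,3]dioxolane-2,4'-inden]-1'(3a'H)-one (C4 ethylene ketal of 5)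
Conditions: HOCH2CH2OH, 4-MeC6H4SO3H·H2O (cat.), 4 Å molecular sieves, rt
Reagents that add atoms: ethylene glycol OCCO
Why: chemoselective ketalisation, the saturated C4 ketone being far more reactive than the conjugated C8 carbonyl, as is usual for enediones of this kind.

Step 5
Reactants: 7 (S)-lactic acid; 8 pivalaldehyde
Product: 9 (2S,5S)-2-tert-butyl-5-methyl-1,3-dioxolan-4-one
Conditions: 4-MeC6H4SO3H (cat.), H2SO4 (cat.), pentane, reflux, water separator; crystallisation (Et2O/pentane, −78 °C)
Reagents that add atoms: none
Why: acid-catalysed acetalisation of the α-hydroxy acid, the cis isomer being favoured and purified by crystallisation, so that the acetal carbon stores the chirality of lactic acid.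

Step 6
Reactants: 6 enone ketal; 9 dioxolanone
Product: 11 aldol adduct (dioxolanone C5 = C9 bonded to the C8 tertiary carbinol of the hydrindene; CH3 cis to tert-butyl; 8β-OH), via lithium enolate 10 (not isolated)
Conditions: LiN(iPr)2, THF, −78 °C; then 6, −78 °C; AcOH, −78 °C
Reagents that add atoms: none
Why: aldol addition under self-regeneration of the stereocentre, the planar enolate adding 1,2 to the C8 carbonyl on the face anti to tert-butyl, so that C9 keeps the lactate geometry with C8 in place of hydrogen.

Step 7
Reactants: 11 aldol adduct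
Product: 12 triol (C8–OH, C9–OH, C11–OH; C4 ketal)
Conditions: LiAlH4, THF, 0 °C → rt; aqueous NaOH work-up
Reagents that add atoms: none
Why: hydride reduction of the lactone carbonyl and collapse of the hemiacetal should free the C9 tertiary and C11 primary hydroxyls without touching C9 or the alkene.

Step 8
Reactants: 12 triol
Product: 14 epoxy alcohol (C8 tertiary allylic carbinol carrying the (S)-2-methyloxiran-2-yl group), via primary tosylate 13 (not isolated)
Conditions: 4-MeC6H4SO2Cl, pyridine, 4-(dimethylamino)pyridine (cat.), CH2Cl2, 0 °C; then K2CO3, MeOH, rt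
Reagents that add atoms: none
Why: selective sulfonylation of the only primary hydroxyl and intramolecular Williamson closure (3-exo-tet) by the C9 alkoxide; no bond to C9 is broken, so the epoxide carbon keeps the lactate-derived configuration.

Step 9
Reactants: 14 epoxy alcohol
Product: 15 4,4-ethylenedioxy-9α-(hydroxymethyl)-5β,9β-dimethyl-Δ1(10)-octalin-8-one
Conditions: ZnBr2 (20 mol %), CH2Cl2, 0 °C → rt
Reagents that add atoms: none
Why: ZnBr2 binds the epoxide oxygen, the tertiary C9–O bond lengthens while the antiperiplanar ring bond C8–C10 shifts to C9 and the C8 hydroxyl collapses to the ketone, a semipinacol rearrangement of a 2,3-epoxy alcohol whose closest precedents are Lewis acid ring enlargements of 1-(oxiranyl)cycloalkanols. Ring B is not closed by a cyclisation: the five-membered ring C5–C6–C7–C8–C10 becomes the six-membered ring C5–C6–C7–C8–C9–C10 by a suprafacial 1,2-alkenyl shift that inserts C9 between C8 and C10. The only new stereocentre, quaternary C9, forms with inversion at the epoxide carbon, so the configuration taken from (S)-lactic acid should place CH3 β and CH2OH α. The step needs C10 and not C7 to migrate, and needs the shift to outrun a hydride shift from C11 or free-cation formation; C10 is an sp2 carbon of the C10=C1 alkene, whose migratory aptitude far exceeds that of the C7 methylene, and alkenyl bridging keeps the shift concerted. Both C8 epimers of 14 can place C8–C10 anti to the C9–O bond and should converge on 15, because the carbinol centre is destroyed.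

Step 10
Reactants: 15 hydroxy ketone
Product: 16 4,4-ethylenedioxy-9α-(hydroxymethyl)-5β,9β-dimethyl-8-methylene-Δ1(10)-octalin
Conditions: Zn, CH2Br2, TiCl4, THF/CH2Cl2, 0 °C → rt
Reagents that add atoms: dibromomethane BrCBr
Why: Takai–Lombardo-type titanium–zinc methylenation, a non-basic reagent that should olefinate the hindered α-quaternary C8 ketone without retro-aldol loss of the β-hydroxymethyl group (carried as its metal alkoxide).

Step 11
Reactants: 16 diene alcohol
Product: 17 4,4-ethylenedioxy-9α-(hydroxymethyl)-5β,8β,9β-trimethyl-10α-H-decalin (trans-fused)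
Conditions: [Ir(cod)(PCy3)(py)]PF6 (5 mol %), H2 (1 atm), CH2Cl2, rt
Reagents that add atoms: none
Why: hydroxyl-directed homogeneous hydrogenation, the α-oriented CH2OH on C9 being homoallylic to both C8=CH2 and C10=C1 and delivering hydrogen to the α face of each (the β face is also blocked by the C5 and C9 methyls), which should set 8β-CH3 and 10α-H together.

Step 12
Reactants: 17 ketal alcohol
Product: 18 9α-(hydroxymethyl)-5β,8β,9β-trimethyl-trans-decalin-4-one
Conditions: 2 M HCl, THF, rt
Reagents that add atoms: water O
Why: acid hydrolysis of the dioxolane; C5 is quaternary, so no centre next to the ketone can epimerise.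

Step 13
Reactants: 18 keto alcohol
Product: 19 9α-(hydroxymethyl)-5β,8β,9β-trimethyl-4-methylene-trans-decalin
Conditions: Ph3PCH3Br, KOtBu, toluene, 90 °C
Reagents that add atoms: methyltriphenylphosphonium bromide C[P+](c1ccccc1)(c1ccccc1)c1ccccc1.[Br-]
Why: Wittig methylenation of the hindered C4 ketone with excess ylide, the primary alkoxide being inert.

Step 14
Reactants: 19 neopentyl alcohol
Product: 20 9α-(iodomethyl)-5β,8β,9β-trimethyl-4-methylene-trans-decalin
Conditions: PPh3, I2, imidazole, toluene, 90 °C
Reagents that add atoms: iodine II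
Why: Appel-type iodination, in which iodide displaces the alkoxyphosphonium group in an SN2 step that is slow at a neopentyl carbon but offers no ionisation path, so no skeletal shift is expected.

Step 15
Reactants: 21 1,2,4,5-tetramethoxybenzene
Product: 22 3-bromo-1,2,4,5-tetramethoxybenzene
Conditions: N-bromosuccinimide (1.0 equiv), MeCN, 0 °C → rt
Reagents that add atoms: N-bromosuccinimide O=C1CCC(=O)N1Br
Why: electrophilic aromatic bromination of the electron-rich arene, whose two free positions are equivalent, so one equivalent should give one monobromide.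

Step 16
Reactants: 20 neopentyl iodide
Product: 23 [(5β,8β,9β-trimethyl-4-methylene-trans-decalin-9α-yl)methyl]zinc iodide (kept as a titrated THF solution under argon and divided between steps 17 and 24)
Conditions: Zn dust (activated with BrCH2CH2Br and Me3SiCl), LiCl, THF, 50 °C
Reagents that add atoms: zinc [Zn]
Why: direct oxidative insertion of zinc into the primary C–I bond, with LiCl solubilising the organozinc as it forms; the insertion is a surface electron-transfer process and needs no backside attack, so the neopentyl position should not block it, and no stereocentre is involved.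

Step 17
Reactants: 23 alkylzinc iodide; 22 aryl bromide
Product: 24 3-[(5β,8β,9β-trimethyl-4-methylene-trans-decalin-9α-yl)methyl]-1,2,4,5-tetramethoxybenzene
Conditions: Pd(OAc)2 (5 mol %), 2-dicyclohexylphosphino-2′,6′-diisopropoxybiphenyl (10 mol %), THF/N-methylpyrrolidone, 60 °C
Reagents that add atoms: none
Why: Negishi sp3–sp2 coupling; the neopentylzinc reagent has no β-hydrogen (C9 is quaternary), so β-hydride elimination cannot compete, and a bulky biarylphosphine should allow coupling with the di-ortho-substituted bromide.

Step 18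
Reactants: 24 exo-olefin arene
Product: 25 3-[(4,5β,8β,9β-tetramethyl-Δ3-trans-octalin-9α-yl)methyl]-1,2,4,5-tetramethoxybenzene
Conditions: RhCl3·3H2O (10 mol %), EtOH, reflux
Reagents that add atoms: none
Why: rhodium hydride-mediated olefin isomerisation, the exocyclic alkene moving to the more stable trisubstituted Δ3 position (quaternary C5 blocks the other direction).

Step 19
Reactants: 25 endo-olefin arene
Product: 26 2,5-dimethoxy-3-[(4,5β,8β,9β-tetramethyl-Δ3-trans-octalin-9α-yl)methyl]-1,4-benzoquinone
Conditions: (NH4)2Ce(NO3)6, MeCN/H2O, 0 °C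
Reagents that add atoms: water O
Why: oxidative demethylation of a para-dimethoxy pair by tetravalent cerium; the two possible para pairs are related by the symmetry of the aryl ring, so one p-quinone should result.

Step 20
Reactants: 26 dimethoxyquinone
Product: 27 2-hydroxy-5-methoxy-3-[(4,5β,8β,9β-tetramethyl-Δ3-trans-octalin-9α-yl)methyl]-1,4-benzoquinone (Δ3 isomer of ilimaquinone)
Conditions: KOH, MeOH/H2O, rt; then dilute HCl
Reagents that add atoms: potassium hydroxide [K+].[OH-]
Why: addition–elimination of hydroxide at a vinylogous ester; the C2 methoxy group flanked by the bulky side chain is twisted out of conjugation and is the one exchanged, as is known for this quinone class, which leaves the C5 methoxy group for the last step.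

Step 21
Reactants: 28 methyl 2,4-dihydroxybenzoate
Product: 29 methyl 5-bromo-2,4-dihydroxybenzoate
Conditions: Br2 (1.0 equiv), AcOH, rt
Reagents that add atoms: bromine BrBr
Why: electrophilic aromatic bromination, C5 (para to the 2-OH, ortho to the 4-OH) being favoured over the hindered C3 between the two hydroxyls.

Step 22
Reactants: 29 bromoresorcylate
Product: 30 methyl 5-bromo-2,4-dihydroxy-3-nitrobenzoate
Conditions: HNO3 (65 %, 1.1 equiv), AcOH, 10 °C
Reagents that add atoms: nitric acid O[N+](=O)[O-]
Why: electrophilic nitration at C3, the only remaining position activated by both hydroxyls.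

Step 23
Reactants: 30 nitro bromoresorcylate
Product: 31 methyl 2,4-diacetoxy-5-bromo-3-nitrobenzoate
Conditions: Ac2O, pyridine, 4-(dimethylamino)pyridine (cat.), CH2Cl2, rt
Reagents that add atoms: acetic anhydride CC(=O)OC(C)=O
Why: acetylation of both phenols removes the acidic protons that would quench the organozinc reagent.

Step 24
Reactants: 23 alkylzinc iodide; 31 aryl bromide
Product: 32 methyl 2,4-diacetoxy-3-nitro-5-[(5β,8β,9β-trimethyl-4-methylene-trans-decalin-9α-yl)methyl]benzoate
Conditions: Pd(OAc)2 (3 mol %), 2-dicyclohexylphosphino-2′,6′-dimethoxybiphenyl (6 mol %), THF, rt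
Reagents that add atoms: none
Why: Negishi coupling, the electron-poor bromide adding readily to zerovalent palladium and the organozinc reagent tolerating ester, acetate and nitro groups.

Step 25
Reactants: 32 diacetate
Product: 33 methyl 2,4-dihydroxy-3-nitro-5-[(5β,8β,9β-trimethyl-4-methylene-trans-decalin-9α-yl)methyl]benzoate
Conditions: K2CO3, MeOH, 0 °C; then 1 M HCl
Reagents that add atoms: none
Why: base-mediated transesterification of the two aryl acetates (activated by the ortho nitro group), the hydrogen-bonded methyl benzoate being unchanged in methanol.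

Step 26
Reactants: 33 nitroresorcinol ester
Product: 34 methyl 3-amino-2,4-dihydroxy-5-[(5β,8β,9β-trimethyl-4-methylene-trans-decalin-9α-yl)methyl]benzoate
Conditions: Na2S2O4, THF/H2O, rt, argon
Reagents that add atoms: none
Why: dithionite reduction of the nitro group, to which the alkene and the ester are inert; 34 should be used at once because aminoresorcinols are air-sensitive.

Step 27
Reactants: 27 hydroxy methoxy quinone; 34 aminoresorcinol ester
Product: 35 nakijiquinone E
Conditions: EtOH, 40 °C, argon
Reagents that add atoms: none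
Why: addition–elimination at the remaining vinylogous ester (quinone C5), the aniline nitrogen displacing methanol to give the vinylogous amide without touching the 2-hydroxyl or any stereocentre.

**Compound list**

1 | 2-methylcyclohexane-1,3-dione | CC1C(=O)CCCC1=O | starting material
2 | acrolein | C=CC=O | starting material
3 | 3-(1-methyl-2,6-dioxocyclohexyl)propanal | CC1(CCC=O)C(=O)CCCC1=O | intermediate
4 | (3aS,7aR)-7a-hydroxy-3a-methylhexahydro-1H-indene-1,4(2H)-dione (cis-fused ketol) | O=C1CC[C@]2(C)C(=O)CCC[C@]12O | intermediate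
5 | (3aS)-3a-methyl-3,3a,5,6-tetrahydro-1H-indene-1,4(2H)-dione | O=C1CC[C@]2(C)C(=O)CCC=C12 | intermediate
6 | C4 ethylene ketal of 5 | O=C1CC[C@]2(C)C3(OCCO3)CCC=C12 | intermediate
7 | (S)-lactic acid | C[C@H](O)C(=O)O | starting material
8 | pivalaldehyde | CC(C)(C)C=O | starting material
9 | (2S,5S)-2-tert-butyl-5-methyl-1,3-dioxolan-4-one | C[C@@H]1O[C@H](C(C)(C)C)OC1=O | intermediate
10 | lithium enolate of 9 | [Li+].CC1=C([O-])O[C@@H](C(C)(C)C)O1 | intermediate
11 | aldol adduct of 6 and 9 (C8–C9 bond; 8β-OH; CH3 cis to tert-butyl) | C[C@]1([C@]2(O)CC[C@]3(C)C4(OCCO4)CCC=C23)O[C@H](C(C)(C)C)OC1=O | intermediate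
12 | triol (C8–OH, C9–OH, C11–OH; C4 ketal) | C[C@](O)(CO)[C@]1(O)CC[C@]2(C)C3(OCCO3)CCC=C12 | intermediate
13 | primary (C11) tosylate of 12 | C[C@](O)(COS(=O)(=O)c1ccc(C)cc1)[C@]2(O)CC[C@]3(C)C4(OCCO4)CCC=C23 | intermediate
14 | epoxy alcohol (C8 carbinol with (S)-2-methyloxiran-2-yl group) | C[C@]1(CO1)[C@]2(O)CC[C@]3(C)C4(OCCO4)CCC=C23 | intermediate
15 | 4,4-ethylenedioxy-9α-(hydroxymethyl)-5β,9β-dimethyl-Δ1(10)-octalin-8-one | O=C1CC[C@]2(C)C3(OCCO3)CCC=C2[C@]1(C)CO | intermediate
16 | 4,4-ethylenedioxy-9α-(hydroxymethyl)-5β,9β-dimethyl-8-methylene-Δ1(10)-octalin | C=C1CC[C@]2(C)C3(OCCO3)CCC=C2[C@]1(C)CO | intermediate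
17 | 4,4-ethylenedioxy-9α-(hydroxymethyl)-5β,8β,9β-trimethyl-trans-decalin | C[C@H]1CC[C@]2(C)C3(OCCO3)CCC[C@H]2[C@]1(C)CO | intermediate
18 | 9α-(hydroxymethyl)-5β,8β,9β-trimethyl-trans-decalin-4-one | C[C@H]1CC[C@]2(C)C(=O)CCC[C@H]2[C@]1(C)CO | intermediate
19 | 9α-(hydroxymethyl)-5β,8β,9β-trimethyl-4-methylene-trans-decalin | C=C1CCC[C@H]2[C@](C)(CO)[C@@H](C)CC[C@]12C | intermediate
20 | 9α-(iodomethyl)-5β,8β,9β-trimethyl-4-methylene-trans-decalin | C=C1CCC[C@H]2[C@](C)(CI)[C@@H](C)CC[C@]12C | intermediate
21 | 1,2,4,5-tetramethoxybenzene | COc1cc(OC)c(OC)cc1OC | starting material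
22 | 3-bromo-1,2,4,5-tetramethoxybenzene | COc1cc(OC)c(OC)c(Br)c1OC | intermediate
23 | [(5β,8β,9β-trimethyl-4-methylene-trans-decalin-9α-yl)methyl]zinc iodide | C=C1CCC[C@H]2[C@](C)(C[Zn]I)[C@@H](C)CC[C@]12C | intermediate
24 | exo-olefin tetramethoxyaryl decalin | C=C1CCC[C@H]2[C@](C)(Cc3c(OC)c(OC)cc(OC)c3OC)[C@@H](C)CC[C@]12C | intermediate
25 | Δ3 (endo-olefin) tetramethoxyaryl decalin | COc1cc(OC)c(OC)c(C[C@]2(C)[C@@H](C)CC[C@]3(C)C(C)=CCC[C@@H]23)c1OC | intermediate
26 | 2,5-dimethoxy-3-alkyl-1,4-benzoquinone (Δ3 decalin) | COC1=CC(=O)C(OC)=C(C[C@]2(C)[C@@H](C)CC[C@]3(C)C(C)=CCC[C@@H]23)C1=O | intermediate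
27 | 2-hydroxy-5-methoxy-3-alkyl-1,4-benzoquinone (Δ3 isomer of ilimaquinone) | COC1=CC(=O)C(O)=C(C[C@]2(C)[C@@H](C)CC[C@]3(C)C(C)=CCC[C@@H]23)C1=O | intermediate
28 | methyl 2,4-dihydroxybenzoate | COC(=O)c1ccc(O)cc1O | starting material
29 | methyl 5-bromo-2,4-dihydroxybenzoate | COC(=O)c1cc(Br)c(O)cc1O | intermediate
30 | methyl 5-bromo-2,4-dihydroxy-3-nitrobenzoate | COC(=O)c1cc(Br)c(O)c([N+](=O)[O-])c1O | intermediate
31 | methyl 2,4-diacetoxy-5-bromo-3-nitrobenzoate | COC(=O)c1cc(Br)c(OC(C)=O)c([N+](=O)[O-])c1OC(C)=O | intermediate
32 | coupled nitro diacetate (exo-olefin decalin) | C=C1CCC[C@H]2[C@](C)(Cc3cc(C(=O)OC)c(OC(C)=O)c([N+](=O)[O-])c3OC(C)=O)[C@@H](C)CC[C@]12C | intermediate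
33 | nitroresorcinol ester | C=C1CCC[C@H]2[C@](C)(Cc3cc(C(=O)OC)c(O)c([N+](=O)[O-])c3O)[C@@H](C)CC[C@]12C | intermediate
34 | aminoresorcinol ester | C=C1CCC[C@H]2[C@](C)(Cc3cc(C(=O)OC)c(O)c(N)c3O)[C@@H](C)CC[C@]12C | intermediate
35 | nakijiquinone E | C=C1CCC[C@H]2[C@](C)(Cc3cc(C(=O)OC)c(O)c(NC4=CC(=O)C(O)=C(C[C@]5(C)[C@@H](C)CC[C@]6(C)C(C)=CCC[C@@H]56)C4=O)c3O)[C@@H](C)CC[C@]12C | target

**Count and risks**

Total step count: 27. Longest linear sequence: 19 steps (steps 1–4, 6–14, 16–20, 27).

Risk 1, step 9. The epoxide may open to a free tertiary cation before the shift, which would erode the configuration at C9, or a hydride shift from C11 or loss of the ketal may compete. The fallback sets out from 6 and returns at 16. Ketone 6 would be ring-expanded directly with methyl 2-diazopropanoate under Sc(OTf)3 and the chiral N,N′-dioxide 1,1′-(propane-1,3-diyl)bis[2-(2,6-diisopropylphenylcarbamoyl)piperidine 1-oxide] (as a single enantiomer, whichever gives the 9β-methyl product). This is a Lewis acid diazo ester homologation with migration of the alkenyl carbon C10, and would give methyl 4,4-ethylenedioxy-5β,9β-dimethyl-8-oxo-Δ1(10)-octalin-9α-carboxylate F1. Methylenation with Zn, CH2Br2 and TiCl4 would give the 8-methylene ester F2, and LiAlH4 would reduce the ester to 16.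

Risk 2, step 17. Transmetalation or reductive elimination with the di-ortho-substituted aryl group may be slow enough for protodezincation of 23 to win. The same zinc reagent is used in step 24, where the bromide is electron-poor and less demanding, so only the route to 24 is replaced. The fallback sets out from 19 and returns at 24. Dess–Martin oxidation of 19 would give 5β,8β,9β-trimethyl-4-methylene-trans-decalin-9α-carbaldehyde F3. Lithiation of 21 (n-C4H9Li, Me2NCH2CH2NMe2, THF, 0 °C) would give 2,3,5,6-tetramethoxyphenyllithium F4, which would add to F3 to give the benzylic carbinol F5 as a mixture of C11 epimers. Dissolving-metal hydrogenolysis (Li, liquid NH3, THF, −78 °C; then NH4Cl) would remove the benzylic hydroxyl and give 24.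

Risk 3, step 10. The hindered C8 ketone may react slowly, and the β-hydroxy ketone may lose formaldehyde by retro-aldol cleavage, or the free hydroxyl may consume the reagent. The fallback sets out from 15 and returns at 16. Silylation (tert-butyldimethylsilyl chloride, imidazole, DMF) would convert 15 into its tert-butyldimethylsilyl ether F6. A Wittig reaction with Ph3P=CH2 (from Ph3PCH3Br and KOtBu, toluene, 90 °C), now free of the retro-aldol pathway, would give the 8-methylene silyl ether F7, and Bu4NF in THF would release 16.

Further compounds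
F1 | step 9 | methyl 4,4-ethylenedioxy-5β,9β-dimethyl-8-oxo-Δ1(10)-octalin-9α-carboxylate | O=C1CC[C@]2(C)C3(OCCO3)CCC=C2[C@]1(C)C(=O)OC
F2 | step 9 | methyl 4,4-ethylenedioxy-5β,9β-dimethyl-8-methylene-Δ1(10)-octalin-9α-carboxylate | C=C1CC[C@]2(C)C3(OCCO3)CCC=C2[C@]1(C)C(=O)OC
F3 | step 17 | 5β,8β,9β-trimethyl-4-methylene-trans-decalin-9α-carbaldehyde | C=C1CCC[C@H]2[C@](C)(C=O)[C@@H](C)CC[C@]12C
F4 | step 17 | 2,3,5,6-tetramethoxyphenyllithium | [Li]c1c(OC)c(OC)cc(OC)c1OC
F5 | step 17 | benzylic carbinol from F3 and F4 (C11 epimers) | C=C1CCC[C@H]2[C@](C)(C(O)c3c(OC)c(OC)cc(OC)c3OC)[C@@H](C)CC[C@]12C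
F6 | step 10 | tert-butyldimethylsilyl ether of 15 | O=C1CC[C@]2(C)C3(OCCO3)CCC=C2[C@]1(C)CO[Si](C)(C)C(C)(C)C
F7 | step 10 | tert-butyldimethylsilyl ether of 16 | C=C1CC[C@]2(C)C3(OCCO3)CCC=C2[C@]1(C)CO[Si](C)(C)C(C)(C)C
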